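**Retrosynthetic overview**
1. Target ⇐ C6 acetal hydrolysis ⇐ ring D closed last by an intramolecular Nozaki–Hiyama–Kishi addition of a C16 vinyl bromide to the C13 ketone (sets C13).
2. C8 quaternary centre and C15 carbinol ⇐ fluoride-mediated aldol of the lactone silyl ketene acetal with 2-bromoacrolein.
3. δ-Lactone (C7–C8 bond) ⇐ 6-exo alkoxycarbonyl-radical cyclisation of a C20 oxalate onto the ring C enone (new step); the enone and C9 ⇐ desymmetrising enol silylation and Saegusa oxidation of a 4-substituted cyclohexanone obtained by hydrogenating a para-oxygenated aryl group.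
4. Quaternary C10 (C9–C10 bond, C20–OH, C1 ketone) ⇐ key semipinacol 1,2-aryl shift of a 2,3-epoxy alcohol made by aryllithium addition to an α-methylene ketone.
5. Ring A ⇐ Robinson annulation, then asymmetric vinyl conjugate addition with Mannich trapping (sets C5). Ring order: A → aryl (latent ring C) → lactone → D.

Assumption: 2-bromoacrolein is bought; the sense of induction of the chiral ligand (step 2) and the chiral lithium amide (step 9) is taken by analogy with 4,4-dimethylcyclohexenone and 4-tert-butylcyclohexanone and the reagent antipode is used if a first run shows the opposite sense; atom labels C1–C20 are the ent-kaurane positions of the target.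

**Step 1**
Reactants: 1 isobutyraldehyde; 2 methyl vinyl ketone
Product: 3 4,4-dimethylcyclohex-2-en-1-one
Conditions: H2SO4 (cat.), toluene, reflux, Dean–Stark
Reagents that add atoms: none
Why: acid-catalysed Robinson annulation (Michael addition of the aldehyde enol, then aldol condensation) is a known one-pot route to this enone and creates no stereocentre.

**Step 2**
Reactants: 3 4,4-dimethylcyclohex-2-en-1-one; 4 vinylmagnesium bromide
Product: 6 (2R,3S)-2-[(dimethylamino)methyl]-4,4-dimethyl-3-vinylcyclohexan-1-one, via dimethylaluminium enolate 5 (not isolated)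
Conditions: 4, Me2AlCl, Et2O, −30 °C; Cu(O2CC4H3S) (5 mol %), (S,S)-Ph2PN[CH(CH3)Ph]2 (10 mol %), 3, −30 °C; then CH2=NMe2+ I−, THF, −30 → 0 °C; aq. NaOH
Reagents that add atoms: dimethylmethyleneiminium iodide, C=[N+](C)C.[I-]
Why: copper-catalysed asymmetric conjugate addition of an alkenylalane sets C5 by ligand control, and the regiodefined aluminium enolate is trapped at C10 in a Mannich reaction anti to the new vinyl group (the C10 centre is erased in step 4).

**Step 3**
Reactants: 6 (2R,3S)-2-[(dimethylamino)methyl]-4,4-dimethyl-3-vinylcyclohexan-1-one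
Product: 8 (2R,3S)-2-[(dimethylamino)methyl]-3-(1,3-dioxolan-2-yl)-4,4-dimethylcyclohexan-1-one, via amino aldehyde triflate salt 7 (not isolated)
Conditions: CF3SO3H (1.05 equiv), CH2Cl2, −78 °C; O3; PPh3; then Me3SiOCH2CH2OSiMe3, Me3SiOTf (0.2 equiv), −78 → −20 °C; aq. NaHCO3
Reagents that add atoms: 1,2-bis(trimethylsilyloxy)ethane, C[Si](C)(C)OCCO[Si](C)(C)C
Why: ozonolysis of the only alkene with the amine protected as its ammonium salt, then Noyori acetalisation, which takes the aldehyde and leaves the ketone at −78 °C; C5 is not enolised under these cold acidic conditions.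

**Step 4**
Reactants: 8 (2R,3S)-2-[(dimethylamino)methyl]-3-(1,3-dioxolan-2-yl)-4,4-dimethylcyclohexan-1-one
Product: 10 (3R)-3-(1,3-dioxolan-2-yl)-4,4-dimethyl-2-methylidenecyclohexan-1-one, via methiodide 9 (not isolated)
Conditions: MeI, acetone, 20 °C; then NaHCO3 (aq.), CH2Cl2, 20 °C
Reagents that add atoms: none
Why: quaternisation and E1cB elimination of the Mannich base give the α-methylene ketone without touching C5; the product is used at once to avoid dimerisation.

**Step 5**
Reactants: 11 4-bromophenol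
Product: 12 1-(benzyloxy)-4-bromobenzene
Conditions: BnBr, K2CO3, acetone, reflux
Reagents that add atoms: benzyl bromide, BrCc1ccccc1
Why: Williamson etherification protects the phenol, makes the ring an electron-rich migrating group for step 7, and is removed by hydrogenolysis in step 8.

**Step 6**
Reactants: 12 1-(benzyloxy)-4-bromobenzene; 10 (3R)-3-(1,3-dioxolan-2-yl)-4,4-dimethyl-2-methylidenecyclohexan-1-one
Product: 14 (1S,3R)-1-[4-(benzyloxy)phenyl]-3-(1,3-dioxolan-2-yl)-4,4-dimethyl-2-methylidenecyclohexan-1-ol, via [4-(benzyloxy)phenyl]lithium 13 (not isolated)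
Conditions: n-BuLi, THF, −78 °C; then 10, −78 °C; H2O
Reagents that add atoms: none
Why: bromine–lithium exchange and 1,2-addition of the aryllithium to the ketone; the C5 dioxolanyl group sits axial (allylic 1,3-strain with the exocyclic methylene) and blocks the syn-axial path, so the aryl group enters equatorially anti to it and the C1 hydroxyl ends cis to C6.

**Step 7 (key step)**
Reactants: 14 (1S,3R)-1-[4-(benzyloxy)phenyl]-3-(1,3-dioxolan-2-yl)-4,4-dimethyl-2-methylidenecyclohexan-1-ol
Product: 16 (2R,3R)-2-[4-(benzyloxy)phenyl]-3-(1,3-dioxolan-2-yl)-2-(hydroxymethyl)-4,4-dimethylcyclohexan-1-one, via epoxy alcohol 15 (not isolated)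
Conditions: VO(acac)2 (5 mol %), t-BuOOH, CH2Cl2, 0 °C; then ZnBr2 (0.3 equiv), −20 → 0 °C
Reagents that add atoms: tert-butyl hydroperoxide, CC(C)(C)OO
Why: hydroxyl-directed epoxidation places the epoxide oxygen syn to the C1 hydroxyl, and the zinc-chelated 2,3-epoxy alcohol undergoes a semipinacol rearrangement in which the aryl group shifts from C1 to C10 anti to the breaking C–O bond, giving the C1 ketone, the C20 alcohol and the quaternary C10 centre with the aryl group trans to C6.

**Step 8**
Reactants: 16 (2R,3R)-2-[4-(benzyloxy)phenyl]-3-(1,3-dioxolan-2-yl)-2-(hydroxymethyl)-4,4-dimethylcyclohexan-1-one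
Product: 18 (2S,3R)-3-(1,3-dioxolan-2-yl)-2-(hydroxymethyl)-4,4-dimethyl-2-(4-oxocyclohexyl)cyclohexan-1-one, via phenol 17 (not isolated)
Conditions: H2 (1 bar), Pd on carbon (10 wt %), EtOH, 25 °C; then H2 (5 bar), 60 °C
Reagents that add atoms: none
Why: benzyl ether hydrogenolysis followed by palladium-catalysed partial hydrogenation of the phenol, which stops at the cyclohexanone because the enol tautomerises and the ketone is reduced only slowly; no stereocentre is touched and C9 becomes a prochiral CH.

**Step 9**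
Reactants: 18 (2S,3R)-3-(1,3-dioxolan-2-yl)-2-(hydroxymethyl)-4,4-dimethyl-2-(4-oxocyclohexyl)cyclohexan-1-one
Product: 19 tris-silyl compound (C20 trimethylsilyl ether; trimethylsilyl enol ethers C1=C2 in ring A and C13=C14 in ring C; 5R,9R,10S)
Conditions: LiN[(S)-CH(CH3)Ph]2 (3.5 equiv), LiCl, Me3SiCl (5 equiv), THF, −100 → −78 °C
Reagents that add atoms: chlorotrimethylsilane, C[Si](C)(C)Cl
Why: chiral lithium amide deprotonation with internal silyl quench (Simpkins–Koga desymmetrisation) removes one diastereotopic α-proton of the 4-substituted cyclohexanone so the enol silane forms on the C14 side, which fixes C9; the ring A ketone (enolisable only at C2) and the C20 alkoxide are silylated in the same operation, which also suppresses retro-aldol loss of formaldehyde.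

**Step 10**
Reactants: 19 tris-silyl compound
Product: 20 (5R,6S)-5-(1,3-dioxolan-2-yl)-6-(hydroxymethyl)-4,4-dimethyl-6-[(1R)-4-oxocyclohex-2-en-1-yl]cyclohex-2-en-1-one
Conditions: Pd(OAc)2 (2.2 equiv), MeCN, 25 °C; then citric acid, MeOH, 0 °C
Reagents that add atoms: none
Why: twofold Saegusa–Ito oxidation converts both enol silanes into enones (C2=C3 in ring A, C14=C8 in ring C) without touching C9, and mild acidic methanolysis frees the C20 alcohol.

**Step 11**
Reactants: 20 (5R,6S)-5-(1,3-dioxolan-2-yl)-6-(hydroxymethyl)-4,4-dimethyl-6-[(1R)-4-oxocyclohex-2-en-1-yl]cyclohex-2-en-1-one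
Product: 22 caesium half-oxalate of 20 at the C20 oxygen, via methyl oxalate 21 (not isolated)
Conditions: MeO2CCOCl, Et3N, DMAP (cat.), CH2Cl2, 0 °C; then CsOH (1.0 equiv), THF/H2O, 20 °C
Reagents that add atoms: methyl chlorooxoacetate, COC(=O)C(Cl)=O; caesium hydroxide, [Cs+].[OH-]
Why: acylation of the neopentyl alcohol and selective saponification of the less hindered methyl ester of the mixed oxalate is the standard preparation of oxalate radical precursors; this reagent supplies C7.

**Step 12 (new step)**
Reactants: 22 caesium half-oxalate of 20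
Product: 23 spiro keto-lactone (7,20-lactone closed on C8; cis-fused to ring C; C13 ketone; ring A enone; 5R,8S,9R,10S)
Conditions: [Ir(dF(CF3)ppy)2(dtbbpy)]PF6 (1 mol %), H2O (10 equiv), DME/DMF (3:1), blue LEDs (450 nm), 30 °C
Reagents that add atoms: none
Why: Proposed new method: the excited iridium photocatalyst oxidises the carboxylate, loss of one CO2 gives a primary alkoxycarbonyl radical that is slow to decarboxylate further, and this nucleophilic radical adds 6-exo-trig to the β-carbon C8 of the ring C enone (the ring A enone is reachable only by mismatched α-attack or a 7-endo path), after which the α-keto radical is reduced by the reduced photocatalyst and protonated, closing the δ-lactone redox-neutrally; the closest known reactions are 5-exo cyclisations of oxalate-derived alkoxycarbonyl radicals onto unactivated alkenes and 6-exo lactonisations of selenocarbonate-derived alkoxycarbonyl radicals; the configuration at C8 does not matter because C8 is planarised in step 13.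

**Step 13**
Reactants: 23 spiro keto-lactone; 24 2-bromoacrolein
Product: 26 aldol adduct (C8 quaternary with a CH(OH)–C(Br)=CH2 arm; C13 ketone; 5R,8S,9S,10S,15S), via bis-silyl ketene acetal 25 (not isolated)
Conditions: LiN(iPr)2 (2.5 equiv), Me3SiCl (3 equiv), THF, −78 °C; pentane, filtration; then 24, [(Me2N)3S][Me3SiF2] (10 mol %), THF, −78 °C; citric acid (aq.), 0 °C
Reagents that add atoms: none
Why: fluoride-catalysed Mukaiyama aldol of the silyl ketene acetal (the C13 ketone is masked in the same pot as its less nucleophilic enol silane) through an open transition state: the aldehyde adds to C8 on the face of the C9 hydrogen (the usual cis-selective angular attack; the other face is shielded by the axial substituent on C10), and with C=O anti to the ketene acetal and the bromovinyl group next to the smaller C14 the C15 hydroxyl comes out syn to C9.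

**Step 14**
Reactants: 26 aldol adduct
Product: 27 target 6-(ethylene acetal) (5R,8S,9S,10S,13S,15R)
Conditions: CrCl2 (8 equiv), NiCl2 (5 mol %), DMF, 25 → 45 °C; H2O
Reagents that add atoms: none
Why: intramolecular Nozaki–Hiyama–Kishi reaction: nickel-catalysed formation of the C16 vinylchromium species and 5-exo addition to the C13 ketone close ring D; the bridged geometry allows attack only from the face carrying the C15 arm, which sets C13, and the enone, lactone and acetal are inert to the organochromium species.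

**Step 15**
Reactants: 27 target 6-(ethylene acetal)
Product: 28 CNP0521079.1
Conditions: AcOH/THF/H2O (3:1:1), 40 °C
Reagents that add atoms: water, O
Why: mild acid hydrolysis of the dioxolane frees the C6 aldehyde without base-mediated epimerisation at C5 and without ionising the tertiary allylic alcohol.

**Compound list**
1 | isobutyraldehyde | CC(C)C=O | starting material
2 | methyl vinyl ketone | CC(=O)C=C | starting material
3 | 4,4-dimethylcyclohex-2-en-1-one | CC1(C)CCC(=O)C=C1 | intermediate
4 | vinylmagnesium bromide | C=C[Mg]Br | starting material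
5 | dimethyl{[(3S)-4,4-dimethyl-3-vinylcyclohex-1-en-1-yl]oxy}aluminium | C[Al](C)OC1=C[C@H](C=C)C(C)(C)CC1 | intermediate
6 | (2R,3S)-2-[(dimethylamino)methyl]-4,4-dimethyl-3-vinylcyclohexan-1-one | O=C1CCC(C)(C)[C@@H](C=C)[C@@H]1CN(C)C | intermediate
7 | (1S,2R)-2-[(dimethylammonio)methyl]-6,6-dimethyl-3-oxocyclohexane-1-carbaldehyde triflate | O=C1CCC(C)(C)[C@@H](C=O)[C@@H]1C[NH+](C)C.[O-]S(=O)(=O)C(F)(F)F | intermediate
8 | (2R,3S)-2-[(dimethylamino)methyl]-3-(1,3-dioxolan-2-yl)-4,4-dimethylcyclohexan-1-one | O=C1CCC(C)(C)[C@@H](C2OCCO2)[C@@H]1CN(C)C | intermediate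
9 | {[(1R,6S)-6-(1,3-dioxolan-2-yl)-5,5-dimethyl-2-oxocyclohexyl]methyl}trimethylammonium iodide | O=C1CCC(C)(C)[C@@H](C2OCCO2)[C@@H]1C[N+](C)(C)C.[I-] | intermediate
10 | (3R)-3-(1,3-dioxolan-2-yl)-4,4-dimethyl-2-methylidenecyclohexan-1-one | O=C1CCC(C)(C)[C@@H](C2OCCO2)C1=C | intermediate
11 | 4-bromophenol | Oc1ccc(Br)cc1 | starting material
12 | 1-(benzyloxy)-4-bromobenzene | Brc1ccc(OCc2ccccc2)cc1 | intermediate
13 | [4-(benzyloxy)phenyl]lithium | [Li]c1ccc(OCc2ccccc2)cc1 | intermediate
14 | (1S,3R)-1-[4-(benzyloxy)phenyl]-3-(1,3-dioxolan-2-yl)-4,4-dimethyl-2-methylidenecyclohexan-1-ol | O[C@@]1(c2ccc(OCc3ccccc3)cc2)CCC(C)(C)[C@@H](C2OCCO2)C1=C | intermediate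
15 | (3S,4R,8R)-4-[4-(benzyloxy)phenyl]-8-(1,3-dioxolan-2-yl)-7,7-dimethyl-1-oxaspiro[2.5]octan-4-ol | O[C@@]1(c2ccc(OCc3ccccc3)cc2)CCC(C)(C)[C@@H](C2OCCO2)[C@]14CO4 | intermediate
16 | (2R,3R)-2-[4-(benzyloxy)phenyl]-3-(1,3-dioxolan-2-yl)-2-(hydroxymethyl)-4,4-dimethylcyclohexan-1-one | O=C1CCC(C)(C)[C@@H](C2OCCO2)[C@]1(CO)c3ccc(OCc4ccccc4)cc3 | intermediate
17 | (2R,3R)-3-(1,3-dioxolan-2-yl)-2-(hydroxymethyl)-2-(4-hydroxyphenyl)-4,4-dimethylcyclohexan-1-one | O=C1CCC(C)(C)[C@@H](C2OCCO2)[C@]1(CO)c3ccc(O)cc3 | intermediate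
18 | (2S,3R)-3-(1,3-dioxolan-2-yl)-2-(hydroxymethyl)-4,4-dimethyl-2-(4-oxocyclohexyl)cyclohexan-1-one | O=C1CCC(C)(C)[C@@H](C2OCCO2)[C@]1(CO)C3CCC(=O)CC3 | intermediate
19 | tris-silyl compound (C20 trimethylsilyl ether; trimethylsilyl enol ethers C1=C2 and C13=C14; 5R,9R,10S) | C[Si](C)(C)OC1=CCC(C)(C)[C@@H](C2OCCO2)[C@]1(CO[Si](C)(C)C)[C@H]3CC=C(O[Si](C)(C)C)CC3 | intermediate
20 | (5R,6S)-5-(1,3-dioxolan-2-yl)-6-(hydroxymethyl)-4,4-dimethyl-6-[(1R)-4-oxocyclohex-2-en-1-yl]cyclohex-2-en-1-one | O=C1C=CC(C)(C)[C@@H](C2OCCO2)[C@]1(CO)[C@H]3C=CC(=O)CC3 | intermediate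
21 | methyl oxalate of 20 (mixed diester at the C20 oxygen) | O=C1C=CC(C)(C)[C@@H](C2OCCO2)[C@]1(COC(=O)C(=O)OC)[C@H]3C=CC(=O)CC3 | intermediate
22 | caesium half-oxalate of 20 at the C20 oxygen | O=C1C=CC(C)(C)[C@@H](C2OCCO2)[C@]1(COC(=O)C(=O)[O-])[C@H]3C=CC(=O)CC3.[Cs+] | intermediate
23 | spiro keto-lactone (5R,8S,9R,10S) | O=C1C[C@H]2[C@@H](CC1)[C@]3(COC2=O)C(=O)C=CC(C)(C)[C@H]3C4OCCO4 | intermediate
24 | 2-bromoacrolein (2-bromoprop-2-enal) | C=C(Br)C=O | starting material
25 | C13 trimethylsilyl enol ether / C7 trimethylsilyl ketene acetal of 23 | C[Si](C)(C)OC1=CC[C@@H]2C(C1)=C(O[Si](C)(C)C)OC[C@]23C(=O)C=CC(C)(C)[C@H]3C4OCCO4 | intermediate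
26 | aldol adduct (5R,8S,9S,10S,15S) | C=C(Br)[C@@H](O)[C@]23CC(=O)CC[C@H]2[C@]1(COC3=O)C(=O)C=CC(C)(C)[C@H]1C4OCCO4 | intermediate
27 | target 6-(ethylene acetal) (5R,8S,9S,10S,13S,15R) | C=C1[C@@H](O)[C@]23C[C@@]1(O)CC[C@H]2[C@]1(COC3=O)C(=O)C=CC(C)(C)[C@H]1C4OCCO4 | intermediate
28 | CNP0521079.1 (5R,8S,9S,10S,13S,15R) | C=C1[C@@H](O)[C@]23C[C@@]1(O)CC[C@H]2[C@]1(COC3=O)C(=O)C=CC(C)(C)[C@H]1C=O | target

**Step count:** 15 steps in total; longest linear sequence 14 steps (steps 1–4 and 6–15; step 5 is the one-step side branch).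

**Three steps most likely to fail**

Step 7 (semipinacol). Risks are ring contraction (migration of C2 instead of the aryl group when the epoxide C–O bond is equatorial) and acid-induced acetal exchange with the neighbouring hydroxyls. The fallback keeps the 1,2-aryl shift but uses neither an epoxide nor a Lewis acid. It sets out from 14: N-iodosuccinimide (NaHCO3, CH2Cl2, −40 °C) forms the iodonium ion on the exocyclic alkene and the aryl group bridges to the tertiary C10 cation from its own face, giving (2S,3R)-2-[4-(benzyloxy)phenyl]-3-(1,3-dioxolan-2-yl)-2-(iodomethyl)-4,4-dimethylcyclohexan-1-one F1. The neopentyl iodide is then oxygenated by a radical chain (Bu3SnH, air, toluene, 0 → 25 °C; oxygen capture of the primary radical outruns a neophyl shift) to the hydroperoxide F2, which PPh3 reduces in the same flask. The fallback rejoins the route at 16.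

Step 12 (new photoredox lactonisation). Risks are a slow 6-exo closure and competing reduction or loss of the oxalate. The fallback uses the known tin-free chain cyclisation of a selenocarbonate and sets out from 20: COCl2 and pyridine (CH2Cl2, 0 °C) give the chloroformate F3, PhSeH and pyridine convert it into the Se-phenyl selenocarbonate F4, and slow addition of (Me3Si)3SiH and AIBN (benzene, 80 °C) generates the same alkoxycarbonyl radical thermally, which cyclises and is quenched by hydrogen-atom transfer. The fallback rejoins the route at 23.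

Step 13 (aldol: reactivity of a tetrasubstituted ketene acetal and the C15 configuration). If the open-transition-state aldol is sluggish or gives the C15 epimer, C15 is instead set after ring closure by a hydroxyl-directed reduction. The fallback sets out from 23: Me3SiOTf and Et3N mask the ketone as the C13 trimethylsilyl enol ether F5; LiN(iPr)2 (THF, −78 °C) gives the lithium lactone enolate, which adds to 24 through the closed chair transition state to give, after AcOH quench and citric acid, the 15-epimeric aldol adduct F6. CrCl2/NiCl2 (DMF) closes ring D to the 15-epimeric diol F7, MnO2 (CH2Cl2) oxidises the secondary allylic alcohol to the 15-ketone F8, and Me4N[BH(OAc)3] (AcOH/MeCN, −20 °C) delivers hydride from the boron bound to the exo C13 hydroxyl onto the exo face of C15; this reagent leaves the ring A enone untouched. The fallback rejoins the route at 27.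

**Further compounds**
F1 | step 7 | (2S,3R)-2-[4-(benzyloxy)phenyl]-3-(1,3-dioxolan-2-yl)-2-(iodomethyl)-4,4-dimethylcyclohexan-1-one | O=C1CCC(C)(C)[C@@H](C2OCCO2)[C@]1(CI)c3ccc(OCc4ccccc4)cc3
F2 | step 7 | (2R,3R)-2-[4-(benzyloxy)phenyl]-3-(1,3-dioxolan-2-yl)-2-(hydroperoxymethyl)-4,4-dimethylcyclohexan-1-one | O=C1CCC(C)(C)[C@@H](C2OCCO2)[C@]1(COO)c3ccc(OCc4ccccc4)cc3
F3 | step 12 | chloroformate of 20 at the C20 oxygen | O=C1C=CC(C)(C)[C@@H](C2OCCO2)[C@]1(COC(Cl)=O)[C@H]3C=CC(=O)CC3
F4 | step 12 | Se-phenyl selenocarbonate of 20 at the C20 oxygen | O=C1C=CC(C)(C)[C@@H](C2OCCO2)[C@]1(COC(=O)[Se]c4ccccc4)[C@H]3C=CC(=O)CC3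
F5 | step 13 | C13 trimethylsilyl enol ether of 23 | C[Si](C)(C)OC1=CC[C@@H]2[C@H](C1)C(=O)OC[C@]23C(=O)C=CC(C)(C)[C@H]3C4OCCO4
F6 | step 13 | 15-epimer of 26 (5R,8S,9S,10S,15R) | C=C(Br)[C@H](O)[C@]23CC(=O)CC[C@H]2[C@]1(COC3=O)C(=O)C=CC(C)(C)[C@H]1C4OCCO4
F7 | step 13 | 15-epimer of 27 (5R,8S,9S,10S,13S,15S) | C=C1[C@H](O)[C@]23C[C@@]1(O)CC[C@H]2[C@]1(COC3=O)C(=O)C=CC(C)(C)[C@H]1C4OCCO4
F8 | step 13 | 15-oxo analogue of 27 (5R,8S,9S,10S,13S) | C=C1C(=O)[C@]23C[C@@]1(O)CC[C@H]2[C@]1(COC3=O)C(=O)C=CC(C)(C)[C@H]1C4OCCO4
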